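## Structural features

The target 18 is an achiral flavone: benzene ring A is fused to a 4-pyranone ring C (a 4H-chromen-4-one), and ring C carries phenyl ring B on C2. There are no stereocentres, so none stand next to each other; the C2–C1' axis is flanked by 2'-OH and 6'-OMe but faces only O1 and C3–H, so it is not a stable stereo-axis. Ring A is fully substituted: C5, C7 and C8 carry methoxy groups, C6 a free hydroxyl and C8a the ring oxygen O1, so five neighbouring oxygens must be told apart and only the one on C6 may end up free. Ring B is 2,6-dioxygenated, which makes the C2–C1' bond doubly ortho-hindered. The fragile points are three: the 6-OH, para to O1 and so a hydroquinone monoether that oxidises easily in base and air; the 5-OMe peri to the C4 carbonyl, the first ether lost to Lewis acids; and the pyranone, which hydroxide opens at C2. The real difficulty is the combination of a pentaoxygenated ring A with a hindered ring B, because the classical 1,3-diketone routes to ring C must join two di-ortho-substituted carbonyl partners. The key step uses the fact that ring C (O1, C2, C3, C4, C4a, C8a) without C3 is the furan ring of a 2-arylbenzofuran-3-ol, whose electron-rich enol ether double bond between the future C2 and C4 can accept a one-carbon unit that becomes C3.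

## Logic of the disconnections

18 ⇒ 17. C3–H is exchanged for C3–Cl, and the O–H bonds at C6 and C2' for O–benzyl bonds. The chlorine is the trace left by the carbon insertion, and both phenols carry the one group that leaves under the conditions that also remove chlorine, so a single reduction ends the synthesis. The gain is that the oxidation-prone 6-OH appears only in the last operation. The forward step must cleave a vinylic C–Cl bond and two aryl benzyl ethers without saturating C2=C3 and without a Lewis acid that would touch the 5-OMe. An amine-free acid acceptor is chosen because amines slow O-debenzylation on palladium.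

17 ⇒ 13 + 14. C2–C3 and C3–C4 are cut, C3 leaves with its chlorine as the one-carbon unit 14, and C2 is rejoined to C4, so the pyranone contracts to the furan ring of 13. Benzofuran positions 4, 5, 6 and 7 correspond to flavone positions 5, 6, 7 and 8, and the names and connectivities of 13 and 17 agree on this, so no structure needs correcting. Cutting here avoids building ring C by a 1,3-dicarbonyl condensation between two hindered partners and leaves an aromatic five-membered ring whose aryl bond can be made by coupling. The demand is high: the carbene from 14 must add to a tetrasubstituted, shielded enol ether, the silyl ether must outlive the base until it has done so, and the cyclopropane must open across the fusion bond.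

13 ⇒ 9 + 11 (through 12). The C2–C1' bond and the O–Si bond are cut. This is the convergent point: ring A with its furanone and ring B arrive as separate, stable pieces, and the ketone α-carbon of 9 is the natural nucleophile for an aryl halide. The forward coupling must join a secondary enolate carbon to a di-ortho-substituted aryl bromide. Because the enol form of the coupled product autoxidises at C2, the enolate 12 is silylated in the same flask and not isolated.

11 ⇒ 10. Only the O–benzyl bond is cut. Electrophilic bromination of a 3-alkoxyphenol goes ortho and para to the hydroxyl and not between the two oxygens, so the bromine is bought in place and the branch costs one step.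

9 ⇒ 7 (through 8). The O1–C2 bond of the furanone is cut, which returns the ortho-hydroxy acetophenone. The gain is a ring-free, fully substituted arene. The forward step needs halogenation at the methyl group only, which the absence of any free ring position secures.

7 ⇒ 6. The O–benzyl bond at the future C6 is cut. The two hydroxyls of 6 differ, since one is hydrogen-bonded to the acetyl group; the forward step must alkylate only the other.

6 ⇒ 4 (through 5). The aryl C–O bond at the future C6 is cut. That carbon is the only C–H of ring A and lies para to the phenol, the position a persulfate oxidation attacks. The gain is a tetraoxygenated arene; the forward step must avoid over-oxidation of an electron-rich phenoxide.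

4 ⇒ 1 + 2 (through 3). The aryl–acyl bond is cut and one O–H is returned to O–CH3. Arene 1 has two equivalent free positions, so the acylation poses no regiochemical question. The demand is that, of the two methoxy groups ortho to the new acetyl group, only the one with a methoxy neighbour is cleaved.

## Other disconnections considered

Alternative 1: The cut removes both bonds that tie ring A to ring C, O1–C8a and C4–C4a. Ring A would arrive as the symmetric aryne 4,5-bis(benzyloxy)-3,6-dimethoxybenzyne A3, released by fluoride from 3,4-bis(benzyloxy)-2,5-dimethoxy-6-(trimethylsilyl)phenyl trifluoromethanesulfonate A2. C2–C3–C4 and ring B would arrive as 3-[2-methoxy-6-(methoxymethoxy)phenyl]prop-2-ynoic acid A1. In the forward key step the carboxylate of A1 would add to A3, and the aryl anion so formed would take the acyl carbon through a four-membered transition state to give the ortho-hydroxyaryl ynone A4. A 6-endo-dig oxa-Michael closure and adjustment of the oxygen substituents would follow.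
- In its favour: the step is strongly convergent, and the symmetry of A3 removes any regiochemical question in the insertion. The slim alkyne means the di-ortho-substituted ring B never has to be coupled at a crowded carbon, and C3 arrives with no halogen to remove. On these points the alternative is better than the chosen plan.
- Against it: the same symmetry puts identical benzyl groups on O6 and O7, so after hydrogenolysis two neighbouring hydroxyls must be told apart by a selective 7-O-methylation that rests on a modest acidity difference. A2 is a hexasubstituted benzene needing a sequence of its own, longer than the way to 9. The acyl shift competes with protonation of the aryl anion, which would stop at O-arylation of the acid, the more so with methoxy groups on both sides of the aryne bond. The ynone can also close 5-exo, and the acetal on ring B requires a carcinogenic alkylating agent.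
- Comparison: on differentiating the ring A oxygens the chosen plan is better; on attaching ring B the alternative is better. Mechanistically both trust the chemoselectivity of a short-lived electrophile and are equal. In step economy the chosen plan should be shorter by about the length of the synthesis of A2 plus the late methylation.

Alternative 2: Ring A itself is taken apart at C5–C6 and, one stage earlier, at C8–C8a. Dimethyl squarate A5 would be attacked at one carbonyl group by the vinyllithium A6, which already carries C4 as a silyl-protected propargylic carbinol, the alkyne and ring B. This gives the 4-alkenyl-4-hydroxycyclobutenone A7. On heating, A7 would undergo four-electron ring opening and six-electron ring closure, the ketene carbon bonding to the methoxy-bearing alkene carbon, and tautomerisation would give the hydroquinone A8.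
- In its favour: the oxygen pattern is written into the building blocks. The two methoxy groups of A5 become 7-OMe and 8-OMe, the ketene oxygen becomes the free 6-OH and the carbinol oxygen becomes O1. Neither a persulfate oxidation nor a selective demethylation is needed, so on regiocontrol of ring A this is better than the chosen plan. The thermal cascade is neutral and metal-free, and the bond to ring B is again made at an unhindered alkyne (equal or better).
- Against it: A6 is a β-methoxy vinyllithium, a species prone to lose lithium methoxide, and it must be generated next to a propargylic C–H bond and a silyl ether after a long linear build. A8 is an electron-rich hydroquinone, and any oxidant used later to raise the carbinol to the ketone level would also oxidise ring A. Protection and redox steps therefore accumulate before ring C can be closed. The single stereocentre of A8 serves no purpose and is erased.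
- Comparison: on structure it is better for ring A and equal for ring B. On mechanism a pericyclic cascade is at least as predictable as a carbene addition. On step economy it is clearly worse, because ring C is still missing after the key step and A6 must be made first.

Alternative 3: The cut is the C2'–O bond of ring B. The substrate would be the flavone-3-carboxylic acid A9, with a plain 2-methoxyphenyl ring B and the 6-oxygen masked as a pivalate. Anodic oxidation of its carboxylate would give an acyloxy radical that attacks C2', and loss of a second electron and a proton would close the six-membered lactone A10. Opening the lactone with hydroxide, decarboxylation at C3 and loss of the pivalate would then reveal 2'-OH, C3–H and 6-OH.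
- In its favour: ring B enters as a simple mono-ortho-substituted unit, so the bond to C2 is less hindered than in 13 (better than the chosen plan). The carboxyl group is a traceless handle, the counterpart of the chlorine in 17 (equal). Only one C–H lies ortho to the biaryl bond, and the oxidant is electricity.
- Against it: ring A of A9, even with the pivalate, is a tetraoxygenated arene that is likely to lose an electron at a lower potential than the carboxylate, so oxidation of ring A competes with the wanted radical. Ipso attack at the methoxy-bearing ortho carbon would cost the 6'-oxygen. The hydroxide needed to open A10 also attacks the pyranone at C2. A9 needs the same ring A chemistry as 9 plus a 3-carboxylated pyranone built by the hindered 1,3-dicarbonyl route that the chosen plan avoids.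
- Comparison: on structure it is better for ring B and equal for ring A. On mechanism the chemoselectivity of an anodic step on so electron-rich a substrate is less predictable than carbene addition to an enol ether. On step economy it is no shorter and probably two or three steps longer.

Key step: step 7

Assumption: 1 and 10 are taken as catalogue compounds; 15 is racemic, and its SMILES shows one enantiomer of the cis-fused pair that the bicyclic frame enforces.

## Route

Step 1
Reactants: 1 1,2,3,5-tetramethoxybenzene; 2 acetyl chloride
Product: 4 1-(2-hydroxy-3,4,6-trimethoxyphenyl)ethan-1-one, via tetramethoxyacetophenone 3 (not isolated)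
Conditions: AlCl3 (2.5 equiv), Et2O, 0 °C to rt; 2 M HCl
Reagents that add atoms: none
Why: Friedel–Crafts acylation at either of the two equivalent free positions of 1 should give 3; AlCl3 held between the carbonyl oxygen and the adjacent methoxy group then cleaves the more crowded ortho O–CH3 bond (the one with a methoxy neighbour), a selectivity well established for polymethoxyaryl ketones.

Step 2
Reactants: 4 1-(2-hydroxy-3,4,6-trimethoxyphenyl)ethan-1-one
Product: 6 1-(2,5-dihydroxy-3,4,6-trimethoxyphenyl)ethan-1-one, via aryl sulfate potassium salt 5 (not isolated)
Conditions: K2S2O8 (1.1 equiv), aq. KOH, 15–20 °C, N2; then HCl to pH 1, 90 °C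
Reagents that add atoms: potassium peroxodisulfate, [K+].[K+].[O-]S(=O)(=O)OOS(=O)(=O)[O-]
Why: Elbs persulfate oxidation: the phenoxide of 4 attacks a peroxide oxygen through its para carbon, the only unsubstituted ring position, to give the aryl sulfate 5, which acid hydrolyses to the hydroquinone 6 (kept under nitrogen because it is air-sensitive).

Step 3
Reactants: 6 1-(2,5-dihydroxy-3,4,6-trimethoxyphenyl)ethan-1-one
Product: 7 1-[3-(benzyloxy)-6-hydroxy-2,4,5-trimethoxyphenyl]ethan-1-one
Conditions: BnBr (1.05 equiv), K2CO3 (1.1 equiv), acetone, reflux, N2
Reagents that add atoms: benzyl bromide, BrCc1ccccc1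
Why: Williamson etherification; the hydroxyl next to the acetyl group is tied up in a hydrogen bond to the carbonyl oxygen and is the weaker nucleophile, so one equivalent of benzyl bromide should alkylate the other hydroxyl selectively.

Step 4
Reactants: 7 1-[3-(benzyloxy)-6-hydroxy-2,4,5-trimethoxyphenyl]ethan-1-one
Product: 9 5-(benzyloxy)-4,6,7-trimethoxy-1-benzofuran-3(2H)-one, via bromoketone 8 (not isolated)
Conditions: CuBr2 (2.1 equiv), EtOAc–CHCl3, reflux; filter, concentrate; then NaOAc, EtOH, reflux
Reagents that add atoms: none
Why: CuBr2 brominates the enol of the aryl methyl ketone (ring A has no free position for nuclear bromination), and acetate then lets the ortho phenoxide displace bromide in a 5-exo-tet Williamson closure, the classical route from ortho-hydroxyacetophenones to benzofuran-3(2H)-ones.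

Step 5
Reactants: 10 2-bromo-3-methoxyphenol
Product: 11 1-(benzyloxy)-2-bromo-3-methoxybenzene
Conditions: BnBr, K2CO3, DMF, rt
Reagents that add atoms: benzyl bromide, BrCc1ccccc1
Why: Williamson etherification of an acidic phenol with no competing nucleophilic site.

Step 6
Reactants: 9 5-(benzyloxy)-4,6,7-trimethoxy-1-benzofuran-3(2H)-one; 11 1-(benzyloxy)-2-bromo-3-methoxybenzene
Product: 13 {5-(benzyloxy)-2-[2-(benzyloxy)-6-methoxyphenyl]-4,6,7-trimethoxy-1-benzofuran-3-yl}oxy(tert-butyl)dimethylsilane, via sodium enolate 12 (not isolated)
Conditions: Pd(OAc)2 (5 mol %), XPhos (10 mol %), NaOtBu (2.3 equiv), toluene, 80 °C, Ar; then TBSCl (2 equiv), DMF, 0 °C to rt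
Reagents that add atoms: tert-butyldimethylsilyl chloride, CC(C)(C)[Si](C)(C)Cl
Why: Palladium-catalysed α-arylation of a ketone enolate: oxidative addition of 11 to zerovalent palladium carrying the bulky biarylphosphine, exchange of bromide for the sodium enolate of 9, and C–C reductive elimination, which bulky ligands and ortho-substituted aryl groups accelerate. The product is deprotonated at once to the aromatic 3-oxidobenzofuran 12, which is too hindered for a second arylation and is silylated on oxygen in the same flask, so that the autoxidation-prone enol never meets air.

Step 7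
Reactants: 13 {5-(benzyloxy)-2-[2-(benzyloxy)-6-methoxyphenyl]-4,6,7-trimethoxy-1-benzofuran-3-yl}oxy(tert-butyl)dimethylsilane; 14 chloroform
Product: 17 6-(benzyloxy)-2-[2-(benzyloxy)-6-methoxyphenyl]-3-chloro-5,7,8-trimethoxy-4H-chromen-4-one, via dichlorocyclopropane adduct 15 (not isolated), via silyloxychromenylium chloride 16 (not isolated)
Conditions: CHCl3 (10 equiv), KOtBu (4 equiv, portionwise), hexane–THF, −30 °C to rt; aq. NH4Cl
Reagents that add atoms: none
Why: Dichlorocarbene, formed by α-elimination from 14 and KOtBu, is electrophilic and should add in a concerted [2+1] fashion to the most electron-rich π bond of 13, the furan C2=C3 bond that carries the ring oxygen on one carbon and the silyloxy group on the other, to give 15 (two transient stereocentres, cis by necessity of the ring fusion, racemic). In the bicyclo[3.1.0] frame of 15 the chlorine lying over the five-membered ring ionises while the fusion bond opens in a disrotatory sense, so the only allyl cation the ring can hold is the ring-expanded one, here the aromatic 4-silyloxy-3-chlorochromenylium ion of 16; chloride (or tert-butoxide, or water at the quench) then takes the silyl group from oxygen and leaves the C4 carbonyl. Ring C is thus closed not by a cyclisation but by expansion of the five-membered ring: C2–C3 and C3–C4 are made in the cycloaddition and the old C2–C4 bond is the one that breaks. The closest known reaction types are the dihalocarbene ring expansion of cyclic silyl enol ethers to 2-halo enones and the Ciamician–Dennstedt one-carbon insertion into indoles and benzofurans. No stereocentre remains in 17, so nothing has to be controlled there. Three selectivities are needed: addition to the enol ether and not to the alkoxyarenes or benzylic C–H bonds (secured by the nucleophilicity of the doubly oxygenated alkene and the small size of the carbene); survival of the O–Si bond until the carbene has added, since a free enolate would be C-dichloromethylated in the Reimer–Tiemann manner (secured by the tert-butyl group on silicon, low temperature, excess 14 and portionwise base); and cleavage of the fusion bond (secured by orbital symmetry and ring strain).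

Step 8
Reactants: 17 6-(benzyloxy)-2-[2-(benzyloxy)-6-methoxyphenyl]-3-chloro-5,7,8-trimethoxy-4H-chromen-4-one
Product: 18 6-hydroxy-2-(2-hydroxy-6-methoxyphenyl)-5,7,8-trimethoxy-4H-chromen-4-one
Conditions: H2 (1 atm), 10% Pd/C, NaOAc (2 equiv), EtOAc–MeOH, rt
Reagents that add atoms: none
Why: Heterogeneous hydrogenolysis on palladium: both aryl benzyl ethers are cleaved and the C3–Cl bond of the α-chloro enone is reduced, with acetate taking up HCl in place of an amine that would slow the debenzylation. The trisubstituted C2=C3 bond is conjugated and shielded by the di-ortho-substituted ring B and should survive at 1 atm.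

## Compound list

1 | 1,2,3,5-tetramethoxybenzene | COc1cc(OC)c(OC)c(OC)c1 | starting material
2 | acetyl chloride | CC(=O)Cl | starting material
3 | 1-(2,3,4,6-tetramethoxyphenyl)ethan-1-one (formed and consumed in step 1) | CC(=O)c1c(OC)c(OC)c(OC)cc1OC | intermediate
4 | 1-(2-hydroxy-3,4,6-trimethoxyphenyl)ethan-1-one | CC(=O)c1c(O)c(OC)c(OC)cc1OC | intermediate
5 | potassium 3-acetyl-4-hydroxy-2,5,6-trimethoxyphenyl sulfate (formed and consumed in step 2) | CC(=O)c1c(O)c(OC)c(OC)c(OS(=O)(=O)[O-])c1OC.[K+] | intermediate
6 | 1-(2,5-dihydroxy-3,4,6-trimethoxyphenyl)ethan-1-one | CC(=O)c1c(O)c(OC)c(OC)c(O)c1OC | intermediate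
7 | 1-[3-(benzyloxy)-6-hydroxy-2,4,5-trimethoxyphenyl]ethan-1-one | CC(=O)c1c(O)c(OC)c(OC)c(OCc2ccccc2)c1OC | intermediate
8 | 1-[3-(benzyloxy)-6-hydroxy-2,4,5-trimethoxyphenyl]-2-bromoethan-1-one (formed and consumed in step 4) | O=C(CBr)c1c(O)c(OC)c(OC)c(OCc2ccccc2)c1OC | intermediate
9 | 5-(benzyloxy)-4,6,7-trimethoxy-1-benzofuran-3(2H)-one | O=C1COc2c(OC)c(OC)c(OCc3ccccc3)c(OC)c12 | intermediate
10 | 2-bromo-3-methoxyphenol | COc1cccc(O)c1Br | starting material
11 | 1-(benzyloxy)-2-bromo-3-methoxybenzene | COc1cccc(OCc2ccccc2)c1Br | intermediate
12 | sodium 5-(benzyloxy)-2-[2-(benzyloxy)-6-methoxyphenyl]-4,6,7-trimethoxy-1-benzofuran-3-olate (formed and consumed in step 6) | COc1cccc(OCc2ccccc2)c1-c1oc2c(OC)c(OC)c(OCc3ccccc3)c(OC)c2c1[O-].[Na+] | intermediate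
13 | {5-(benzyloxy)-2-[2-(benzyloxy)-6-methoxyphenyl]-4,6,7-trimethoxy-1-benzofuran-3-yl}oxy(tert-butyl)dimethylsilane | COc1cccc(OCc2ccccc2)c1-c1oc2c(OC)c(OC)c(OCc3ccccc3)c(OC)c2c1O[Si](C)(C)C(C)(C)C | intermediate
14 | chloroform | ClC(Cl)Cl | starting material
15 | {5-(benzyloxy)-1a-[2-(benzyloxy)-6-methoxyphenyl]-1,1-dichloro-3,4,6-trimethoxy-1,1a-dihydro-6bH-cyclopropa[b][1]benzofuran-6b-yl}oxy(tert-butyl)dimethylsilane, racemic, cis ring fusion with aryl and silyloxy groups on the same face (formed and consumed in step 7) | COc1cccc(OCc2ccccc2)c1[C@@]12Oc3c(OC)c(OC)c(OCc4ccccc4)c(OC)c3[C@]1(O[Si](C)(C)C(C)(C)C)C2(Cl)Cl | intermediate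
16 | 6-(benzyloxy)-2-[2-(benzyloxy)-6-methoxyphenyl]-4-[(tert-butyldimethylsilyl)oxy]-3-chloro-5,7,8-trimethoxychromenylium chloride (formed and consumed in step 7) | COc1cccc(OCc2ccccc2)c1-c1[o+]c2c(OC)c(OC)c(OCc3ccccc3)c(OC)c2c(O[Si](C)(C)C(C)(C)C)c1Cl.[Cl-] | intermediate
17 | 6-(benzyloxy)-2-[2-(benzyloxy)-6-methoxyphenyl]-3-chloro-5,7,8-trimethoxy-4H-chromen-4-one | COc1cccc(OCc2ccccc2)c1-c1oc2c(OC)c(OC)c(OCc3ccccc3)c(OC)c2c(=O)c1Cl | intermediate
18 | 6-hydroxy-2-(2-hydroxy-6-methoxyphenyl)-5,7,8-trimethoxy-4H-chromen-4-one (6,2'-dihydroxy-5,7,8,6'-tetramethoxyflavone) | COc1cccc(O)c1-c1cc(=O)c2c(OC)c(O)c(OC)c(OC)c2o1 | target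

## Step count and least certain steps

Total: 8 steps. Longest linear sequence: 7 steps (1 → 4 → 6 → 7 → 9 → 13 → 17 → 18); the only branch is the one-step preparation of 11.

**Step 7 (key step).** The most likely failure is loss of the silyl group to tert-butoxide before the carbene has added, after which the free enolate is attacked at carbon and the ring is not expanded. The second risk is slow cyclopropanation of the tetrasubstituted, doubly shielded double bond, so that the carbene is consumed by alkoxide.
Fallback: abandon the insertion and build ring C by Baker–Venkataraman-type 1,3-dicarbonyl chemistry, setting out from 7 and 11 and rejoining the route at 18.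
- Bromine–lithium exchange of 11 (n-BuLi, THF, −78 °C) and carboxylation with CO2 would give 2-(benzyloxy)-6-methoxybenzoic acid F1.
- (COCl)2 with catalytic DMF would convert F1 into 2-(benzyloxy)-6-methoxybenzoyl chloride F2.
- Acetophenone 7, deprotonated twice with LiHMDS (3 equiv, THF, −78 °C), would be C-acylated by F2 to 1-[3-(benzyloxy)-6-hydroxy-2,4,5-trimethoxyphenyl]-3-[2-(benzyloxy)-6-methoxyphenyl]propane-1,3-dione F3.
- Cyclodehydration (catalytic TsOH, toluene, 80 °C) would give 6-(benzyloxy)-2-[2-(benzyloxy)-6-methoxyphenyl]-5,7,8-trimethoxy-4H-chromen-4-one F4.
- Hydrogenolysis (H2, 10% Pd/C, EtOAc–MeOH) would then give 18.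

**Step 6.** Oxidative addition and reductive elimination with the di-ortho-substituted bromide may be slow. Hydrodebromination of 11 and base-induced self-condensation of 9 would then take over, and silylation of the crowded enolate oxygen may be incomplete.
Fallback: reverse the polarity at C2, setting out from 9 and 11 and returning at 13.
- Silylation of 9 (TBSOTf, Et3N, CH2Cl2, 0 °C) would give {[5-(benzyloxy)-4,6,7-trimethoxy-1-benzofuran-3-yl]oxy}(tert-butyl)dimethylsilane F5.
- Zincation of its C2–H bond with TMPZnCl·LiCl (THF, rt) would give {5-(benzyloxy)-3-[(tert-butyldimethylsilyl)oxy]-4,6,7-trimethoxy-1-benzofuran-2-yl}zinc chloride F6. A carbon–zinc bond is chosen because it should not trigger migration of silicon from oxygen to carbon.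
- Negishi coupling of F6 with 11 (Pd(OAc)2, SPhos, THF, 50 °C) would give 13.

**Step 8.** Cleavage of the C–Cl bond may lag behind debenzylation, and prolonged exposure to hydrogen invites saturation of C2=C3.
Fallback: change the bond to be cleaved, setting out from 13 and returning at 18.
- Ring expansion with dibromocarbene (CHBr3, KOtBu, hexane–THF, −30 °C to rt) would give 6-(benzyloxy)-2-[2-(benzyloxy)-6-methoxyphenyl]-3-bromo-5,7,8-trimethoxy-4H-chromen-4-one F7.
- Its C–Br bond is hydrogenolysed far more readily, so H2, 10% Pd/C and NaOAc at short contact time would give 18.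

**Step 2.** Conversion in persulfate oxidations is often incomplete, and the electron-rich phenoxide is prone to further oxidation and oligomerisation.
Fallback: oxidise to the quinone level and reduce back, setting out from 4 and returning at 6.
- Teuber oxidation with (KSO3)2NO (potassium nitrosodisulfonate) in buffered water–acetone would take the phenol, whose para position is free, to 2-acetyl-3,5,6-trimethoxycyclohexa-2,5-diene-1,4-dione F8.
- Reduction with Na2S2O4 in water–EtOAc would give 6.

## Further compounds

F1 | step 7 | 2-(benzyloxy)-6-methoxybenzoic acid | COc1cccc(OCc2ccccc2)c1C(=O)O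
F2 | step 7 | 2-(benzyloxy)-6-methoxybenzoyl chloride | COc1cccc(OCc2ccccc2)c1C(=O)Cl
F3 | step 7 | 1-[3-(benzyloxy)-6-hydroxy-2,4,5-trimethoxyphenyl]-3-[2-(benzyloxy)-6-methoxyphenyl]propane-1,3-dione | COc1cccc(OCc2ccccc2)c1C(=O)CC(=O)c1c(O)c(OC)c(OC)c(OCc2ccccc2)c1OC
F4 | step 7 | 6-(benzyloxy)-2-[2-(benzyloxy)-6-methoxyphenyl]-5,7,8-trimethoxy-4H-chromen-4-one | COc1cccc(OCc2ccccc2)c1-c1cc(=O)c2c(OC)c(OCc3ccccc3)c(OC)c(OC)c2o1
F5 | step 6 | {[5-(benzyloxy)-4,6,7-trimethoxy-1-benzofuran-3-yl]oxy}(tert-butyl)dimethylsilane | CC(C)(C)[Si](C)(C)Oc1coc2c(OC)c(OC)c(OCc3ccccc3)c(OC)c12
F6 | step 6 | {5-(benzyloxy)-3-[(tert-butyldimethylsilyl)oxy]-4,6,7-trimethoxy-1-benzofuran-2-yl}zinc chloride | CC(C)(C)[Si](C)(C)Oc1c([Zn]Cl)oc2c(OC)c(OC)c(OCc3ccccc3)c(OC)c12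
F7 | step 8 | 6-(benzyloxy)-2-[2-(benzyloxy)-6-methoxyphenyl]-3-bromo-5,7,8-trimethoxy-4H-chromen-4-one | COc1cccc(OCc2ccccc2)c1-c1oc2c(OC)c(OC)c(OCc3ccccc3)c(OC)c2c(=O)c1Br
F8 | step 2 | 2-acetyl-3,5,6-trimethoxycyclohexa-2,5-diene-1,4-dione | CC(=O)C1=C(OC)C(=O)C(OC)=C(OC)C1=O
A1 | alternative 1 | 3-[2-methoxy-6-(methoxymethoxy)phenyl]prop-2-ynoic acid | COCOc1cccc(OC)c1C#CC(=O)O
A2 | alternative 1 | 3,4-bis(benzyloxy)-2,5-dimethoxy-6-(trimethylsilyl)phenyl trifluoromethanesulfonate | COc1c(OCc2ccccc2)c(OCc2ccccc2)c(OC)c([Si](C)(C)C)c1OS(=O)(=O)C(F)(F)F
A3 | alternative 1 | 4,5-bis(benzyloxy)-3,6-dimethoxybenzyne | COC1=C(OCc2ccccc2)C(OCc2ccccc2)=C(OC)C#C1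
A4 | alternative 1 | 1-[3,4-bis(benzyloxy)-6-hydroxy-2,5-dimethoxyphenyl]-3-[2-methoxy-6-(methoxymethoxy)phenyl]prop-2-yn-1-one | COCOc1cccc(OC)c1C#CC(=O)c1c(O)c(OC)c(OCc2ccccc2)c(OCc2ccccc2)c1OC
A5 | alternative 2 | dimethyl squarate (3,4-dimethoxycyclobut-3-ene-1,2-dione) | COC1=C(OC)C(=O)C1=O
A6 | alternative 2 | {5-[2-(benzyloxy)-6-methoxyphenyl]-3-[(tert-butyldimethylsilyl)oxy]-1-methoxypent-1-en-4-yn-2-yl}lithium (racemic, alkene geometry immaterial) | [Li]C(=COC)C(O[Si](C)(C)C(C)(C)C)C#Cc1c(OC)cccc1OCc1ccccc1
A7 | alternative 2 | 4-{5-[2-(benzyloxy)-6-methoxyphenyl]-3-[(tert-butyldimethylsilyl)oxy]-1-methoxypent-1-en-4-yn-2-yl}-4-hydroxy-2,3-dimethoxycyclobut-2-en-1-one (mixture of diastereomers) | COC=C(C(O[Si](C)(C)C(C)(C)C)C#Cc1c(OC)cccc1OCc1ccccc1)C1(O)C(OC)=C(OC)C1=O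
A8 | alternative 2 | 2-[3-[2-(benzyloxy)-6-methoxyphenyl]-1-(tert-butyldimethylsilyloxy)prop-2-ynyl]-3,5,6-trimethoxybenzene-1,4-diol (racemic) | COc1c(O)c(OC)c(OC)c(O)c1C(O[Si](C)(C)C(C)(C)C)C#Cc1c(OC)cccc1OCc1ccccc1
A9 | alternative 3 | 5,7,8-trimethoxy-2-(2-methoxyphenyl)-4-oxo-6-(pivaloyloxy)-4H-chromene-3-carboxylic acid | COc1ccccc1-c1oc2c(OC)c(OC)c(OC(=O)C(C)(C)C)c(OC)c2c(=O)c1C(=O)O
A10 | alternative 3 | ring B-fused lactone pivalate: tetramethoxy-6H,7H-chromeno[4,3-b]chromene-6,7-dione with the pivaloyloxy group on the ring A carbon para to the pyranone oxygen | COc1cccc2oc(=O)c3c(=O)c4c(OC)c(OC(=O)C(C)(C)C)c(OC)c(OC)c4oc3c12
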